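(The data stem from a simulated flask on assumed constants, noise included.)

An equivalent, one mole of partner per mole of solid substrate charged, is the unit to read these flasks in. Take the two as combining one to one, so that one equivalent is the zero of the scale: above it the solid substrate is the limiting reagent, below it the partner.

| setting | amber | grey | epsilon | zeta | theta | alpha | delta |
|---|---|---|---|---|---|---|---|
| solid substrate | 0.047 M | 0.71 M | 0.50 M | 0.080 M | 0.60 M | 1.0 M | 0.31 M |
| partner | 0.326 M | 0.326 M | 0.326 M | 0.326 M | 0.326 M | 0.326 M | 0.326 M |
| remark | run made earlier | run made earlier |  |  |  |  |  |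
| time |  |  | 3.0 min | 3.0 min | 3.0 min | 3.0 min | 3.0 min |

| run | time / min | target / % | solid substrate / % |
|---|---|---|---|
| amber | 0.250 | 62.4 | 27.4 |
| amber | 0.833 | 98.5 | 0 |
| amber | 1.33 | 97.0 | 0.2 |
| amber | 2.00 | 95.8 | 0 |
| amber | 3.00 | 94.4 | 0.1 |
| grey | 0.250 | 3.7 | 95.1 |
| grey | 0.417 | 7.5 | 92.0 |
| grey | 0.833 | 14.4 | 84.8 |
| grey | 1.50 | 23.9 | 74.4 |
| grey | 3.00 | 38.7 | 59.3 |

(standard deviation of a reading: 0.3 percentage points)

1. the flasks by amount of target, in percent of the solid substrate charged, highest first, at 3.0 min (epsilon / zeta / theta / alpha / delta)
2. the same order at 12 min (epsilon / zeta / theta / alpha / delta)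
3. the amount of target, in percent of the solid substrate charged of the flask you put first, at 3.0 min
4. the amount of target, in percent of the solid substrate charged of the flask you put last, at 3.0 min

- the analysis behind the earlier runs scatters by 0.3 percentage points, standard deviation
- at the start none of the solid substrate is in solution
- what has only dissolved of solid substrate counts as not reacted
- a reading or a percentage of target counts all its forms, free or not

Read the earlier runs as fractions of the charge. After 0.250 min amber had turned 9.00 % of its partner charge into target and grey 8.06 %, although grey carried 15.1 times amber's charge, so the partner's spending looks little moved by the charge while solid stands. Grey's last reading gives the fraction of the partner charge turned into target by 3.0 min, 84.3 %: call it the partner draw. At this partner charge, a flask's target fraction should be the draw times its equivalents, capped by the charge.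

Now turn the question round: what would alpha need to lead zeta at 3.0 min? Alpha stands at 0.326 equivalents, and amber, with its partner in excess, read 94.4 %. Matching that takes a draw of 290 %, more than the partner charge, while a complete draw gives alpha 32.6 %. My own reckoning therefore gives alpha 27.5 %, theta 45.8 %, epsilon 55.0 % and delta, at 1.05 equivalents, 88.6 %. For zeta the draw asks 343 % of the charge, so I put zeta near amber's reading.

The forecast gives zeta > delta > epsilon > theta > alpha at 3.0 min and delta > zeta > epsilon > theta > alpha at 12 min, with 94.6 % first and 27.5 % last, on the ground that “target forms by 3 min, whatever the loading”. Its delta, about 85, stands below mine.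

The flasks give zeta > delta > epsilon > theta > alpha at 3.0 min and delta > zeta > epsilon > theta > alpha at 12 min, with 96.4 % first and 27.2 % last, so the forecast stands.

    solid substrate → decomposition product (k = 3.60 × 10⁻⁵ s⁻¹)
    dissolved substrate + partner → target (k = 1.50 L mol⁻¹ s⁻¹)
    target ⇌ isomer of the product (K = 2.50, k = 0.00140 s⁻¹)
    solid substrate ⇌ dissolved substrate, rate k4*(cs4 - [dissolved substrate]) while solid is left; crystals form when [dissolved substrate] > cs4 (solubility = 13.0 mM, k = 0.260 s⁻¹)
    solid product ⇌ target, rate k5*(cs5 - [target]) while solid is left; crystals form when [target] > cs5 (solubility = 12.0 mM, k = 1.70 s⁻¹)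

At 3.00 min alpha still holds 16 % of its partner, where the draw leaves 15.7 %, and 70.9 % of its solid substrate stands unreacted. Delta, nearly at the zero of the scale, gives 87.9 % against the draw's 88.6 %.

The neighbour of alpha with 1.7 M of solid substrate stands at 0.192 equiv, so the draw gives 16.2 % target at 3.0 min. That flask gives 16.0 %.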